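**Plan**
- Retrosynthetic cuts: the C–O bonds of the three esters; C9–C10 (aldol) and C8–C9 (methyl addition) in the side chain; the C3–C4 bond in the ring.
- Enabling feature: in the cyclohexane ring, C3 (secondary carbinol) and C4 (tertiary carbinol, its OH on the same face as O5, O6 and the C1 substituent) are adjacent oxygen-bearing carbons. This is an acyloin retron, so two carbonyl carbons can be joined by polarity reversal.
- Forward order: (S)-carvone is oxygenated at C6 and C5, its C3=C4 alkene is cut to a C3 aldehyde and a C4 methyl ketone, and the only ring is closed again by a carbene-catalysed benzoin reaction. Reduction and ester installation at C5/C6 follow, then the chain C8–C13 is grown from the isopropenyl group (enal, methyl ketone, aldol, reductive esterification) and the silyl groups are removed.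
- Stereochemistry: C1 from (S)-carvone; C6 by Rubottom oxidation then Mitsunobu inversion; C5 by Luche reduction; C4 in the benzoin closure (substrate chair, reinforced by the chiral carbene); C3 by axial hydride delivery; C10 by the Ipc2BCl aldol; C8 by the Evans–Tishchenko 1,3-anti reduction; the Z alkenes come from angelic acid.

Key step: step 8

Remark on locants (not IUPAC): ring C1 (bears the isopropenyl group, later the side chain), C2 (CH2), C3, C4 (methyl-bearing), C5, C6; chain C7(=C14H2), C8, C9, C10, C11. β is the ring face of the C1 substituent, α the opposite face.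
Assumption: the sense of induction of the chiral triazolium salt (step 8) is taken from its behaviour with simple substrates; both enantiomers of this salt and of Ipc2BCl (step 21) are equally available.

**Step 1**
Reactants: 1 (S)-(+)-carvone
Product: 3 trimethylsilyl dienol ether of carvone (C5–OSiMe3, C5=C6 and C3=C4), via lithium dienolate 2 (not isolated)
Conditions: LiN(i-Pr)2 (commercial solution, 1.1 equiv), THF, −78 °C; Me3SiCl, −78 → 0 °C; pentane extraction
Reagents that add atoms: chlorotrimethylsilane, C[Si](C)(C)Cl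
Why: Kinetic deprotonation of the enone at the α' carbon C6 gives the cross-conjugated dienolate, which is trapped on oxygen (silyl enol ether formation); C1 is untouched.

**Step 2**
Reactants: 3 trimethylsilyl dienol ether of carvone
Product: 5 trans-6-hydroxycarvone (6α-OH), via 6α-trimethylsilyloxy ketone 4 (not isolated)
Conditions: mCPBA (1.05 equiv), hexane–CH2Cl2, −15 °C; then 1 M HCl (cat.), THF–H2O, 0 °C
Reagents that add atoms: 3-chloroperbenzoic acid, OOC(=O)c1cccc(Cl)c1
Why: Rubottom oxidation: the peracid attacks the electron-rich silyl enol ether at C6 on the face away from the neighbouring isopropenyl group, and silyl migration then hydrolysis give the trans α'-hydroxy enone.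

**Step 3**
Reactants: 5 trans-6-hydroxycarvone
Product: 6 cis-6-(4-nitrobenzoyloxy)carvone (6β ester)
Conditions: 4-nitrobenzoic acid, PPh3, diisopropyl azodicarboxylate, THF, 0 °C → rt
Reagents that add atoms: 4-nitrobenzoic acid, OC(=O)c1ccc(cc1)[N+](=O)[O-]
Why: Mitsunobu reaction: the C6 oxyphosphonium ion, activated by the adjacent carbonyl, is displaced by the carboxylate with inversion, which puts O6 on the β face, cis to the isopropenyl group.

**Step 4**
Reactants: 6 cis-6-(4-nitrobenzoyloxy)carvone
Product: 8 1β-isopropenyl-4-methylcyclohex-3-ene-5β,6β-diol, via hydroxy nitrobenzoate 7 (not isolated)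
Conditions: NaBH4, CeCl3·7H2O, MeOH, −78 °C; then K2CO3 (cat.), MeOH, 0 °C → rt
Reagents that add atoms: none
Why: Luche 1,2-reduction: hydride adds to C5 axially from the α face, anti to the pseudoaxial C6 ester, giving the 5β allylic alcohol (all-cis with C1 and C6), and catalytic methoxide then transesterifies the nitrobenzoate.

**Step 5**
Reactants: 8 1β-isopropenyl-4-methylcyclohex-3-ene-5β,6β-diol
Product: 9 3β,4β-epoxy-1β-isopropenyl-4-methylcyclohexane-5β,6β-diol
Conditions: VO(acac)2 (5 mol %), t-BuOOH (in decane, 1.5 equiv), CH2Cl2, 0 °C → rt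
Reagents that add atoms: tert-butyl hydroperoxide, CC(C)(C)OO
Why: Hydroxyl-directed vanadium-catalysed epoxidation: the allylic C5 and homoallylic C6 hydroxyls deliver the peroxide to the β face of the C3=C4 alkene only, so the undirected isopropenyl group is left alone; the epoxide configuration is erased in step 7.

**Step 6**
Reactants: 9 epoxy diol
Product: 10 3β,4β-epoxy-1β-isopropenyl-5β,6β-(isopropylidenedioxy)-4-methylcyclohexane
Conditions: 2,2-dimethoxypropane, pyridinium p-toluenesulfonate (cat.), acetone, 0 °C → rt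
Reagents that add atoms: 2,2-dimethoxypropane, COC(C)(C)OC
Why: Acid-catalysed acetal exchange closes the cis-fused dioxolane on the 5β,6β-diol under conditions mild enough for the epoxide.

**Step 7**
Reactants: 10 epoxy acetonide
Product: 11 (3R,4S,5S)-3-isopropenyl-4,5-(isopropylidenedioxy)-6-oxoheptanal (C3 aldehyde, C4 methyl ketone in ring locants)
Conditions: H5IO6 (1.3 equiv), THF–Et2O, 0 °C, short reaction time; used without storage
Reagents that add atoms: orthoperiodic acid, OI(=O)(O)(O)(O)O
Why: Periodic acid opens the epoxide and cleaves the resulting glycol in one flask (oxidative epoxide cleavage), giving the aldehyde and the methyl ketone; at 0 °C the ring-fused acetonide and the isopropenyl group should survive, and C1, C5, C6 are untouched.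

**Step 8**
Reactants: 11 keto-aldehyde
Product: 12 4β-hydroxy-1β-isopropenyl-5β,6β-(isopropylidenedioxy)-4α-methylcyclohexan-3-one
Conditions: (5aS,10bR)-2-(pentafluorophenyl)-5a,10b-dihydro-4H,6H-indeno[2,1-b][1,2,4]triazolo[4,3-d][1,4]oxazin-2-ium tetrafluoroborate (10 mol %), Et3N (10 mol %), toluene (0.05 M), rt
Reagents that add atoms: none
Why: The carbene adds to the unhindered C3 aldehyde and a proton shift gives the hydroxy-enamine (acyl anion equivalent), whose C3 attacks the C4 ketone; loss of the carbene leaves the C3 ketone beside the new C4 tertiary alcohol. The closest known reaction is the triazolium-catalysed intramolecular crossed aldehyde–ketone benzoin that gives six-membered tertiary α-ketols. The cyclohexane closes in a 6-exo-trig mode, C3 adding to the C4 carbonyl carbon with the C=O bond outside the new ring. The C4 stereocentre is set by the substrate chair: the isopropenyl group is equatorial, the cis-fused dioxolane holds O5 equatorial and O6 axial, and the ketone methyl takes the equatorial site to avoid a 1,3-diaxial clash with O6, so C3 adds to the Re face and O4 ends axial on the β face, hydrogen-bonded to the enaminol OH; the indanol-derived carbene is chosen to reinforce this face. The step needs the aldehyde alone to act as acyl donor and the benzoin to outrun aldol closure and C5 epimerisation; only the aldehyde can form the hydroxy-enamine, and the acidic pentafluorophenyl triazolium salt needs no more than a catalytic amount of the weak base Et3N.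

**Step 9**
Reactants: 12 α-ketol
Product: 13 1β-isopropenyl-5β,6β-(isopropylidenedioxy)-4α-methylcyclohexane-3β,4β-diol
Conditions: NaBH4, MeOH, −40 → 0 °C
Reagents that add atoms: none
Why: Borohydride reduction: hydride adds axially to the α face of the C3 ketone, anti to the axial C4 oxygen and away from the β-face acetonide, giving the equatorial 3β alcohol cis to O4.

**Step 10**
Reactants: 13 diol acetonide
Product: 14 3β-(tert-butyldimethylsilyloxy) derivative of 13 (C4–OH free)
Conditions: t-BuMe2SiCl, imidazole, DMF, rt → 40 °C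
Reagents that add atoms: tert-butyldimethylsilyl chloride, CC(C)(C)[Si](C)(C)Cl
Why: Silyl ether formation: under imidazole conditions only the secondary equatorial C3 hydroxyl reacts, and the tertiary C4 hydroxyl stays free.

**Step 11**
Reactants: 14 silyl ether acetonide
Product: 15 3β-(tert-butyldimethylsilyloxy)-1β-isopropenyl-4α-methylcyclohexane-4β,5β,6β-triol
Conditions: AcOH–H2O (4:1), 45 °C
Reagents that add atoms: none
Why: Acid-catalysed acetal hydrolysis; the hindered secondary silyl ether and the isopropenyl group tolerate warm aqueous acetic acid.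

**Step 12**
Reactants: 16 angelic acid (2 equiv)
Product: 17 angelic anhydride
Conditions: N,N'-dicyclohexylcarbodiimide (0.5 equiv), CH2Cl2, 0 °C → rt; filtration
Reagents that add atoms: none
Why: Carbodiimide dehydration of two acid molecules to the symmetrical anhydride under neutral conditions that do not isomerise the Z alkene.

**Step 13**
Reactants: 15 triol; 17 angelic anhydride
Product: 19 5-O-angelate of 15 (C4–OH and C6–OH free), via dibutylstannylene acetal 18 (not isolated)
Conditions: Bu2SnO (1.05 equiv), toluene, reflux with azeotropic removal of water; then 17 (1.2 equiv), rt → 45 °C; aqueous work-up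
Reagents that add atoms: none
Why: Regioselective acylation through a dibutylstannylene acetal: in the chair O5 is equatorial and O6 axial, the tin acetal of a cis-diol is acylated at its equatorial oxygen, and the tertiary C4 hydroxyl does not react.

**Step 14**
Reactants: 19 monoangelate
Product: 20 6-O-acetate of 19
Conditions: Ac2O, pyridine, 4-(dimethylamino)pyridine (cat.), CH2Cl2, 0 °C → rt
Reagents that add atoms: acetic anhydride, CC(=O)OC(C)=O
Why: Nucleophile-catalysed acetylation of the remaining secondary (axial) C6 hydroxyl; the tertiary C4 hydroxyl is too hindered to react at this temperature.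

**Step 15**
Reactants: 20 acetate angelate
Product: 21 4-O-triethylsilyl ether of 20
Conditions: Et3SiOTf, 2,6-lutidine, CH2Cl2, −78 → 0 °C
Reagents that add atoms: triethylsilyl trifluoromethanesulfonate, CC[Si](CC)(CC)OS(=O)(=O)C(F)(F)F
Why: Silyl triflate silylation of the tertiary C4 hydroxyl, which masks it before the organometallic and boron steps; the esters are inert.

**Step 16**
Reactants: 21 fully protected ring with isopropenyl group
Product: 23 enal (C7(=C14H2)–C8HO at C1), via allylic alcohol 22 (not isolated)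
Conditions: SeO2 (0.3 equiv), t-BuOOH (in decane, 2 equiv), CH2Cl2, 0 °C → rt; then MnO2 (excess), CH2Cl2, rt
Reagents that add atoms: selenium dioxide (oxygen carrier, reoxidised), O=[Se]=O; tert-butyl hydroperoxide, CC(C)(C)OO
Why: Selenium dioxide allylic oxidation (ene reaction, then [2,3]-shift) at the isopropenyl methyl group, the C1–H being deactivated by the neighbouring acetate, followed by MnO2 oxidation of the allylic alcohol to the 2-substituted propenal.

**Step 17**
Reactants: 23 enal
Product: 24 C8 methyl carbinol (C7(=C14H2)–C8H(OH)–C9H3, both C8 epimers)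
Conditions: MeMgBr (1.3 equiv), THF, −78 °C; H2O quench
Reagents that add atoms: methylmagnesium bromide, C[Mg]Br
Why: Grignard 1,2-addition to the enal, which at −78 °C is much faster than attack on the hindered acetate and angelate; the C8 epimer mixture is removed in step 18.

**Step 18**
Reactants: 24 methyl carbinol
Product: 25 methyl enone (C7(=C14H2)–C8(=O)–C9H3)
Conditions: Dess–Martin periodinane, CH2Cl2, 0 °C → rt; used promptly
Reagents that add atoms: none
Why: Dess–Martin oxidation of the secondary allylic alcohol to the α-methylene methyl ketone under near-neutral conditions.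

**Step 19**
Reactants: 26 methyl 2-hydroxyisobutyrate
Product: 27 methyl 2-methyl-2-(triethylsilyloxy)propanoate
Conditions: Et3SiOTf, 2,6-lutidine, CH2Cl2, 0 °C
Reagents that add atoms: triethylsilyl trifluoromethanesulfonate, CC[Si](CC)(CC)OS(=O)(=O)C(F)(F)F
Why: Silyl triflate silylation of the tertiary hydroxyl.

**Step 20**
Reactants: 27 silyloxy ester
Product: 28 2-methyl-2-(triethylsilyloxy)propanal
Conditions: i-Bu2AlH (1.05 equiv), CH2Cl2, −78 °C; aqueous potassium sodium tartrate work-up
Reagents that add atoms: none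
Why: Partial reduction of the ester: the chelated tetrahedral aluminium hemiacetal of the α-silyloxy ester is stable at −78 °C and releases the aldehyde on work-up.

**Step 21**
Reactants: 25 methyl enone; 28 2-methyl-2-(triethylsilyloxy)propanal
Product: 30 (10R)-β-hydroxy ketone (C8 ketone, C10–OH, C11–OSiEt3), via diisopinocampheylboron enolate 29 (not isolated)
Conditions: Ipc2BCl (1.5 equiv, enantiomer chosen for the 10R aldol), Et3N (2 equiv), Et2O, −78 → 0 °C; 28, −78 → −20 °C; then pH 7 buffer, MeOH, 30% H2O2, 0 °C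
Reagents that add atoms: none
Why: Reagent-controlled boron aldol reaction: the chloroborane and Et3N enolise the ketone on its only enolisable side (C9), and the chosen diisopinocampheylboron enolate is expected to add to the Re face of the aldehyde, which sets C10 as R.

**Step 22**
Reactants: 16 angelic acid
Product: 31 (Z)-2-methylbut-2-en-1-ol
Conditions: LiAlH4, Et2O, 0 °C → rt; aqueous NaOH work-up
Reagents that add atoms: none
Why: Hydride reduction of the acid to the primary allylic alcohol, 1,2-selective and with retention of the Z geometry.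

**Step 23**
Reactants: 31 (Z)-2-methylbut-2-en-1-ol
Product: 32 (Z)-2-methylbut-2-enal
Conditions: MnO2 (excess), CH2Cl2, rt, dark; filtered, concentrated cold and used at once as a solution
Reagents that add atoms: none
Why: MnO2 oxidation of the allylic alcohol, a neutral heterogeneous method that keeps the Z geometry of this isomerisation-prone enal.

**Step 24**
Reactants: 30 β-hydroxy ketone; 32 (Z)-2-methylbut-2-enal
Product: 33 (8R,10R)-C10 angelate with free C8–OH (C3–OSiMe2t-Bu, C4–OSiEt3, C11–OSiEt3)
Conditions: SmI2 (0.3 equiv, THF solution), 32 (5 equiv), THF, −10 °C, dark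
Reagents that add atoms: none
Why: Evans–Tishchenko reduction: the C10 hydroxyl forms a hemiacetal with 32 on trivalent samarium, and intramolecular hydride transfer through a chair-like six-membered chelate reduces the C8 ketone anti to O10 (C8 R) while O10 becomes the angelate.

**Step 25**
Reactants: 33 tris-silyl ether
Product: 34 CNP0325091.1 (target; 1R,3R,4R,5S,6S,8R,10R in the locants used here)
Conditions: HF·pyridine, pyridine, THF, 0 °C → rt
Reagents that add atoms: none
Why: Fluoride cleavage of the three silyl ethers under buffered, weakly acidic conditions that avoid acyl migration and leave the esters, the allylic alcohol and the Z alkenes untouched.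

**Compound list**
1 | (S)-(+)-carvone | C=C(C)[C@H]1CC=C(C)C(=O)C1 | starting material
2 | lithium dienolate of 1 (C5–OLi, C5=C6, C3=C4) | C=C(C)[C@H]1CC=C(C)C([O-])=C1.[Li+] | intermediate
3 | trimethylsilyl dienol ether of 1 | C=C(C)[C@H]1CC=C(C)C(O[Si](C)(C)C)=C1 | intermediate
4 | 6α-(trimethylsilyloxy)carvone (O6 trans to isopropenyl) | C=C(C)[C@H]1CC=C(C)C(=O)[C@@H]1O[Si](C)(C)C | intermediate
5 | trans-6-hydroxycarvone, (5R,6R)-6-hydroxy-2-methyl-5-(prop-1-en-2-yl)cyclohex-2-en-1-one | C=C(C)[C@H]1CC=C(C)C(=O)[C@@H]1O | intermediate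
6 | cis-6-(4-nitrobenzoyloxy)carvone (6β ester) | C=C(C)[C@H]1CC=C(C)C(=O)[C@H]1OC(=O)c2ccc(cc2)[N+](=O)[O-] | intermediate
7 | 1β-isopropenyl-4-methylcyclohex-3-ene-5β,6β-diol 6-(4-nitrobenzoate) | C=C(C)[C@H]1CC=C(C)[C@@H](O)[C@H]1OC(=O)c2ccc(cc2)[N+](=O)[O-] | intermediate
8 | 1β-isopropenyl-4-methylcyclohex-3-ene-5β,6β-diol (all-cis) | C=C(C)[C@H]1CC=C(C)[C@@H](O)[C@H]1O | intermediate
9 | 3β,4β-epoxy-1β-isopropenyl-4-methylcyclohexane-5β,6β-diol | C=C(C)[C@H]1C[C@H]2O[C@@]2(C)[C@@H](O)[C@H]1O | intermediate
10 | 5,6-O-isopropylidene derivative of 9 | C=C(C)[C@H]1C[C@H]2O[C@@]2(C)[C@H]3OC(C)(C)O[C@@H]13 | intermediate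
11 | (3R,4S,5S)-3-isopropenyl-4,5-(isopropylidenedioxy)-6-oxoheptanal | C=C(C)[C@@H](CC=O)[C@@H]1OC(C)(C)O[C@@H]1C(C)=O | intermediate
12 | 4β-hydroxy-1β-isopropenyl-5β,6β-(isopropylidenedioxy)-4α-methylcyclohexan-3-one | C=C(C)[C@H]1CC(=O)[C@@](C)(O)[C@H]2OC(C)(C)O[C@@H]12 | intermediate
13 | 1β-isopropenyl-5β,6β-(isopropylidenedioxy)-4α-methylcyclohexane-3β,4β-diol | C=C(C)[C@H]1C[C@@H](O)[C@@](C)(O)[C@H]2OC(C)(C)O[C@@H]12 | intermediate
14 | 3-O-(tert-butyldimethylsilyl) ether of 13 | C=C(C)[C@H]1C[C@@H](O[Si](C)(C)C(C)(C)C)[C@@](C)(O)[C@H]2OC(C)(C)O[C@@H]12 | intermediate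
15 | 3β-(tert-butyldimethylsilyloxy)-1β-isopropenyl-4α-methylcyclohexane-4β,5β,6β-triol | C=C(C)[C@H]1C[C@@H](O[Si](C)(C)C(C)(C)C)[C@@](C)(O)[C@@H](O)[C@H]1O | intermediate
16 | angelic acid, (Z)-2-methylbut-2-enoic acid | C/C=C(/C)C(=O)O | starting material
17 | angelic anhydride | C/C=C(/C)C(=O)OC(=O)/C(C)=C\C | intermediate
18 | 5,6-O-dibutylstannylene acetal of 15 | C=C(C)[C@H]1C[C@@H](O[Si](C)(C)C(C)(C)C)[C@@](C)(O)[C@H]2O[Sn](CCCC)(CCCC)O[C@@H]12 | intermediate
19 | 5-O-angelate of 15 | C=C(C)[C@H]1C[C@@H](O[Si](C)(C)C(C)(C)C)[C@@](C)(O)[C@@H](OC(=O)/C(C)=C\C)[C@H]1O | intermediate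
20 | 6-O-acetate of 19 | C=C(C)[C@H]1C[C@@H](O[Si](C)(C)C(C)(C)C)[C@@](C)(O)[C@@H](OC(=O)/C(C)=C\C)[C@H]1OC(C)=O | intermediate
21 | 4-O-triethylsilyl ether of 20 | C=C(C)[C@H]1C[C@@H](O[Si](C)(C)C(C)(C)C)[C@@](C)(O[Si](CC)(CC)CC)[C@@H](OC(=O)/C(C)=C\C)[C@H]1OC(C)=O | intermediate
22 | allylic alcohol: 21 with the isopropenyl methyl oxidised to CH2OH | C=C(CO)[C@H]1C[C@@H](O[Si](C)(C)C(C)(C)C)[C@@](C)(O[Si](CC)(CC)CC)[C@@H](OC(=O)/C(C)=C\C)[C@H]1OC(C)=O | intermediate
23 | enal: 21 with the isopropenyl methyl oxidised to CHO (C8) | C=C(C=O)[C@H]1C[C@@H](O[Si](C)(C)C(C)(C)C)[C@@](C)(O[Si](CC)(CC)CC)[C@@H](OC(=O)/C(C)=C\C)[C@H]1OC(C)=O | intermediate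
24 | C8 methyl carbinol from 23 (mixture of C8 epimers) | C=C(C(C)O)[C@H]1C[C@@H](O[Si](C)(C)C(C)(C)C)[C@@](C)(O[Si](CC)(CC)CC)[C@@H](OC(=O)/C(C)=C\C)[C@H]1OC(C)=O | intermediate
25 | methyl enone, C7(=C14H2)–C8(=O)–C9H3 on the protected ring | C=C(C(C)=O)[C@H]1C[C@@H](O[Si](C)(C)C(C)(C)C)[C@@](C)(O[Si](CC)(CC)CC)[C@@H](OC(=O)/C(C)=C\C)[C@H]1OC(C)=O | intermediate
26 | methyl 2-hydroxyisobutyrate | COC(=O)C(C)(C)O | starting material
27 | methyl 2-methyl-2-(triethylsilyloxy)propanoate | COC(=O)C(C)(C)O[Si](CC)(CC)CC | intermediate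
28 | 2-methyl-2-(triethylsilyloxy)propanal | O=CC(C)(C)O[Si](CC)(CC)CC | intermediate
29 | diisopinocampheylboron enolate of 25 (C8(=C9H2)–O–B(Ipc)2, Ipc configuration omitted from the SMILES) | C=C(OB(C2CC3CC(C2C)C3(C)C)C2CC3CC(C2C)C3(C)C)C(=C)[C@H]1C[C@@H](O[Si](C)(C)C(C)(C)C)[C@@](C)(O[Si](CC)(CC)CC)[C@@H](OC(=O)/C(C)=C\C)[C@H]1OC(C)=O | intermediate
30 | (10R)-aldol: C8 ketone, C10–OH, C11–OSiEt3 | C=C(C(=O)C[C@@H](O)C(C)(C)O[Si](CC)(CC)CC)[C@H]1C[C@@H](O[Si](C)(C)C(C)(C)C)[C@@](C)(O[Si](CC)(CC)CC)[C@@H](OC(=O)/C(C)=C\C)[C@H]1OC(C)=O | intermediate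
31 | (Z)-2-methylbut-2-en-1-ol | C/C=C(/C)CO | intermediate
32 | (Z)-2-methylbut-2-enal | C/C=C(/C)C=O | intermediate
33 | (8R,10R)-10-O-angelate, 8-OH; 3-O-SiMe2t-Bu, 4-O-SiEt3, 11-O-SiEt3 | C=C([C@H](O)C[C@@H](OC(=O)/C(C)=C\C)C(C)(C)O[Si](CC)(CC)CC)[C@H]1C[C@@H](O[Si](C)(C)C(C)(C)C)[C@@](C)(O[Si](CC)(CC)CC)[C@@H](OC(=O)/C(C)=C\C)[C@H]1OC(C)=O | intermediate
34 | CNP0325091.1 | C=C([C@H](O)C[C@@H](OC(=O)/C(C)=C\C)C(C)(C)O)[C@H]1C[C@@H](O)[C@@](C)(O)[C@@H](OC(=O)/C(C)=C\C)[C@H]1OC(C)=O | target

**Step count**
Total: 25 steps. Longest linear sequence: 20 steps (1–11, 13–18, 21, 24, 25).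

**Steps most likely to fail**

Step 8. The ketone may be attacked on the wrong face, or base-induced epimerisation at C5 and aldol closure may outrun the carbene pathway. The fallback sets out from 10 and comes back at 12 without opening the ring. Hydroxide (KOH, DMSO–H2O, heat) opens the β-epoxide at the less substituted C3 with inversion to give the 3α,4β-diol acetonide F1. Its tertiary C4–O bond is the one made by the hydroxyl-directed epoxidation, so the C4 configuration is fixed. Oxidation of the secondary hydroxyl (SO3·pyridine, DMSO, Et3N) then gives 12.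

Step 24. The enal or the forming ester may isomerise from Z to E on the Lewis-acidic samarium alkoxide, hemiacetal formation at the hindered C10 hydroxyl may be slow, or the acyl group may migrate from O10 to O8. The fallback sets out from 30 and comes back at 34. Evans–Saksena reduction (Me4NBH(OAc)3, MeCN–AcOH, −30 °C) should give the anti-8,10-diol F2. The less hindered allylic C8 hydroxyl is silylated selectively (Et3SiCl, imidazole, CH2Cl2, −20 °C) to give the 8-O-triethylsilyl ether F3. Yamaguchi esterification of the C10 hydroxyl with 16 (2,4,6-trichlorobenzoyl chloride, Et3N, toluene, warming, no nucleophilic catalyst) gives the 10-O-angelate F4. HF·pyridine under the conditions of step 25 removes all four silyl groups to give 34.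

Step 16. The selenium ene reaction may take the ring methine C1–H in place of the methyl group, over-oxidise, or attack the allylic methyls of the angelate. The fallback sets out from 21 and comes back at 23. Ene-type chlorination with HOCl made from Ca(OCl)2 and CO2 (CH2Cl2–H2O, 0 °C) gives the allylic chloride F5. Oxidation with trimethylamine N-oxide in DMSO at rt then gives the enal 23.

**Further compounds**
F1 | step 8 | 1β-isopropenyl-5β,6β-(isopropylidenedioxy)-4α-methylcyclohexane-3α,4β-diol | C=C(C)[C@H]1C[C@H](O)[C@@](C)(O)[C@H]2OC(C)(C)O[C@@H]12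
F2 | step 24 | (8R,10R)-8,10-diol from 30 | C=C([C@H](O)C[C@@H](O)C(C)(C)O[Si](CC)(CC)CC)[C@H]1C[C@@H](O[Si](C)(C)C(C)(C)C)[C@@](C)(O[Si](CC)(CC)CC)[C@@H](OC(=O)/C(C)=C\C)[C@H]1OC(C)=O
F3 | step 24 | 8-O-triethylsilyl ether of F2 | C=C([C@H](O[Si](CC)(CC)CC)C[C@@H](O)C(C)(C)O[Si](CC)(CC)CC)[C@H]1C[C@@H](O[Si](C)(C)C(C)(C)C)[C@@](C)(O[Si](CC)(CC)CC)[C@@H](OC(=O)/C(C)=C\C)[C@H]1OC(C)=O
F4 | step 24 | 10-O-angelate of F3 | C=C([C@H](O[Si](CC)(CC)CC)C[C@@H](OC(=O)/C(C)=C\C)C(C)(C)O[Si](CC)(CC)CC)[C@H]1C[C@@H](O[Si](C)(C)C(C)(C)C)[C@@](C)(O[Si](CC)(CC)CC)[C@@H](OC(=O)/C(C)=C\C)[C@H]1OC(C)=O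
F5 | step 16 | allylic chloride: 21 with the isopropenyl methyl converted to CH2Cl | C=C(CCl)[C@H]1C[C@@H](O[Si](C)(C)C(C)(C)C)[C@@](C)(O[Si](CC)(CC)CC)[C@@H](OC(=O)/C(C)=C\C)[C@H]1OC(C)=O
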